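**Retrosynthetic overview**

1. Numbering used: ring A is the 5-alkylresorcinol ring, ring B the 4-aryloxy-3,5-dihydroxyphenyl ring; the chain runs from C1' (the (R)-carbinol on ring B) to C14' (CH2 on ring A), with the (Z)-alkene at C8'=C9'.
2. Rings A and B are bought; the only ring formed is the 22-membered macrocycle, closed last at C3'–C4' by a one-pot hydroboration / copper-catalysed C(sp3)–C(sp3) Suzuki–Miyaura coupling of an open-chain ene–tosylate, followed by MOM and silyl removal.
3. Enabling feature: C2' and C3' sit next to the benzylic carbinol C1' on ring B, so they can be carried as the vinyl group of an (R)-1-arylallyl silyl ether (C3' becomes a primary alkylborane, boron γ to oxygen). C4' begins the unfunctionalised C4'–C7' run and can bear a primary tosylate, and the only other alkene, C8'=C9', is 1,2-disubstituted and ignored by 9-BBN.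
4. Open-chain precursor: the ring A–C14' bond comes from a B-alkyl Suzuki–Miyaura coupling of an aryl bromide with a C11 (Z)-dienyl tosylate (hex-5-yn-1-ol + 5-bromopent-1-ene, then semi-hydrogenation); C1' is set by catalytic asymmetric vinylation of the ring B aldehyde.
5. The hindered diaryl ether is made first, by Chan–Lam coupling of 4-hydroxy-3,5-bis(methoxymethoxy)benzaldehyde (from 3,4,5-trihydroxybenzaldehyde) with a ring A boronic acid (from 3,5-dibromophenol).

Key step: step 13

Remark: the carbinol centre in the target SMILES corresponds to (R) (OH > ring B carbon > C2' > H); the descriptor stays (R) in all intermediates because the aryl group also outranks vinyl.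

**Route**

Step 1
Reactants: 1 3,4,5-trihydroxybenzaldehyde
Product: 2 3,5-dihydroxy-4-(prop-2-enyloxy)benzaldehyde
Conditions: allyl bromide (1.0 equiv), KHCO3 (1.1 equiv), DMF, rt
Reagents that add atoms: allyl bromide, C=CCBr
Why: Williamson ether synthesis; the 4-OH, para to the formyl group, is by far the most acidic phenol, so the weak base ionises only this position and one equivalent of allyl bromide should alkylate it selectively.

Step 2
Reactants: 2 3,5-dihydroxy-4-(prop-2-enyloxy)benzaldehyde
Product: 3 3,5-bis(methoxymethoxy)-4-(prop-2-enyloxy)benzaldehyde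
Conditions: MOMCl (2.6 equiv), iPr2NEt (3 equiv), CH2Cl2, 0 °C to rt
Reagents that add atoms: chloromethyl methyl ether, COCCl
Why: Acetal (MOM ether) formation at the two remaining, equivalent phenols under amine base; the aldehyde and the allyl ether are inert.

Step 3
Reactants: 3 3,5-bis(methoxymethoxy)-4-(prop-2-enyloxy)benzaldehyde
Product: 4 4-hydroxy-3,5-bis(methoxymethoxy)benzaldehyde
Conditions: Pd(PPh3)4 (2 mol %), K2CO3 (3 equiv), MeOH, rt; work-up at pH 5
Reagents that add atoms: none
Why: Tsuji–Trost-type deallylation; zerovalent palladium ionises the aryl allyl ether (the stabilised phenoxide is a good leaving group) and methoxide takes over the allyl unit, while aldehyde and MOM ethers are untouched.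

Step 4
Reactants: 5 3,5-dibromophenol
Product: 6 1,3-dibromo-5-(methoxymethoxy)benzene
Conditions: MOMCl (1.3 equiv), iPr2NEt (1.5 equiv), CH2Cl2, 0 °C to rt
Reagents that add atoms: chloromethyl methyl ether, COCCl
Why: MOM protection of the phenol (acetal formation), giving a base-stable group that survives organolithium and cross-coupling chemistry.

Step 5
Reactants: 6 1,3-dibromo-5-(methoxymethoxy)benzene
Product: 8 [3-bromo-5-(methoxymethoxy)phenyl]boronic acid, via aryllithium 7 (not isolated)
Conditions: B(OiPr)3 (1.3 equiv), toluene/THF, −78 °C, then n-BuLi (1.0 equiv) added slowly (in situ quench); −78 to −20 °C; aq. NH4Cl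
Reagents that add atoms: triisopropyl borate, CC(C)OB(OC(C)C)OC(C)C; water, O
Why: Bromine–lithium exchange at one of two equivalent C–Br bonds with immediate borylation; the anionic arylborate resists a second exchange, and the mild aqueous work-up keeps the MOM ether.

Step 6
Reactants: 4 4-hydroxy-3,5-bis(methoxymethoxy)benzaldehyde; 8 [3-bromo-5-(methoxymethoxy)phenyl]boronic acid
Product: 9 4-[3-bromo-5-(methoxymethoxy)phenoxy]-3,5-bis(methoxymethoxy)benzaldehyde
Conditions: 8 (2 equiv), Cu(OAc)2 (30 mol %), pyridine (5 equiv), 4 Å molecular sieves, CH2Cl2, O2 (balloon), rt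
Reagents that add atoms: none
Why: Chan–Lam oxidative C–O coupling, the room-temperature copper-mediated aryl ether synthesis known to tolerate 2,6-disubstituted and acidic phenols, aryl bromides and aldehydes; the small MOM groups keep the flanked phenol accessible.

Step 7
Reactants: 9 4-[3-bromo-5-(methoxymethoxy)phenoxy]-3,5-bis(methoxymethoxy)benzaldehyde
Product: 10 (1R)-1-{4-[3-bromo-5-(methoxymethoxy)phenoxy]-3,5-bis(methoxymethoxy)phenyl}prop-2-en-1-ol
Conditions: (CH2=CH)2Zn (2 equiv, from CH2=CHMgBr and ZnCl2), (2R)-(+)-3-exo-morpholinoisoborneol [(+)-MIB, 10 mol %], toluene, −20 to 0 °C; aq. NH4Cl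
Reagents that add atoms: divinylzinc, C=C[Zn]C=C
Why: Amino-alcohol-catalysed enantioselective addition of a vinylzinc reagent to an aromatic aldehyde; the zinc aminoalkoxide of (+)-MIB binds aldehyde and vinylzinc in a bimetallic six-membered transition state and should deliver vinyl to the Re face, setting C1' as (R) (the (−)-ligand is the one that gives (S)-carbinols from aryl aldehydes).

Step 8
Reactants: 10 (1R)-1-{4-[3-bromo-5-(methoxymethoxy)phenoxy]-3,5-bis(methoxymethoxy)phenyl}prop-2-en-1-ol
Product: 11 tert-butyl{[(1R)-1-{4-[3-bromo-5-(methoxymethoxy)phenoxy]-3,5-bis(methoxymethoxy)phenyl}prop-2-en-1-yl]oxy}dimethylsilane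
Conditions: TBSCl (1.5 equiv), imidazole (3 equiv), DMF, rt
Reagents that add atoms: tert-butyldimethylsilyl chloride, CC(C)(C)[Si](C)(C)Cl
Why: Silyl ether formation under basic conditions that cannot ionise the benzylic, allylic alcohol or disturb the MOM ethers.

Step 9
Reactants: 12 hex-5-yn-1-ol; 13 5-bromopent-1-ene
Product: 15 undec-10-en-5-yn-1-ol, via dilithio alkynolate 14 (not isolated)
Conditions: n-BuLi (2.1 equiv), THF/DMPU, −78 to 0 °C; then 13 (1.1 equiv), 0 °C to rt; aq. NH4Cl
Reagents that add atoms: none
Why: Alkynide alkylation (SN2); in the alkoxide/acetylide dianion only the carbon end is nucleophilic enough to displace the primary bromide.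

Step 10
Reactants: 15 undec-10-en-5-yn-1-ol
Product: 16 (5Z)-undeca-5,10-dien-1-ol
Conditions: H2 (1 atm, stopped after 1.0 equiv), nickel boride from Ni(OAc)2·4H2O and NaBH4 (5 mol %), ethylenediamine, EtOH, rt
Reagents that add atoms: none
Why: Syn semi-hydrogenation of the internal alkyne on amine-poisoned nickel boride gives the (Z)-alkene; the alkyne binds this catalyst far more strongly than an alkene, so the terminal vinyl group should survive.

Step 11
Reactants: 16 (5Z)-undeca-5,10-dien-1-ol
Product: 17 (5Z)-undeca-5,10-dien-1-yl 4-methylbenzenesulfonate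
Conditions: TsCl (1.2 equiv), Et3N (2 equiv), DMAP (5 mol %), CH2Cl2, 0 °C
Reagents that add atoms: 4-methylbenzenesulfonyl chloride, Cc1ccc(cc1)S(=O)(=O)Cl
Why: Sulfonylation of the primary alcohol (tosylate formation), installing the leaving group at the future C4'.

Step 12
Reactants: 17 (5Z)-undeca-5,10-dien-1-yl 4-methylbenzenesulfonate; 11 tert-butyl{[(1R)-1-{4-[3-bromo-5-(methoxymethoxy)phenoxy]-3,5-bis(methoxymethoxy)phenyl}prop-2-en-1-yl]oxy}dimethylsilane
Product: 19 (5Z)-11-{3-[4-((1R)-1-{[tert-butyl(dimethyl)silyl]oxy}prop-2-en-1-yl)-2,6-bis(methoxymethoxy)phenoxy]-5-(methoxymethoxy)phenyl}undec-5-en-1-yl 4-methylbenzenesulfonate, via B-alkyl-9-BBN 18 (not isolated)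
Conditions: 17 (1.3 equiv), 9-BBN (1.2 equiv), THF, 0 °C to rt; then 11 (1.0 equiv), PdCl2(dppf) (5 mol %), K3PO4 (3 M aq., 3 equiv), THF/DMF, 50 °C
Reagents that add atoms: none
Why: B-alkyl Suzuki–Miyaura coupling; 9-BBN hydroborates only the terminal alkene of 17 (anti-Markovnikov) and the borane couples with the aryl bromide, while the primary tosylate, the silyl ether and the vinyl group of 11 are not attacked by the palladium catalyst, and using less 9-BBN than 17 leaves no B–H for that vinyl group.

Step 13
Reactants: 19 (5Z)-11-{3-[4-((1R)-1-{[tert-butyl(dimethyl)silyl]oxy}prop-2-en-1-yl)-2,6-bis(methoxymethoxy)phenoxy]-5-(methoxymethoxy)phenyl}undec-5-en-1-yl 4-methylbenzenesulfonate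
Product: 21 protected macrocycle [(1'R,8'Z)-22-membered ring of the target with C1'–OTBS and the three phenols as MOM ethers], via B-alkyl-9-BBN 20 (not isolated)
Conditions: 9-BBN (1.1 equiv), THF, 0 °C to rt; then syringe-pump addition (12 h) to CuI (20 mol %), LiOtBu (3 equiv), DMF, 60 °C, final concentration 2 mM
Reagents that add atoms: none
Why: Proposed new method: 9-BBN adds B–H across the monosubstituted C2'=C3' vinyl group (boron on C3') and leaves the 1,2-disubstituted C8'=C9' alkene alone; LiOtBu converts the B-alkyl-9-BBN into a borate that passes the C3' alkyl group to monovalent copper, and the resulting alkylcopper (alkoxycuprate) displaces the primary C4' tosylate by SN2, the closest known reaction being the intermolecular copper-catalysed Suzuki–Miyaura-type coupling of B-alkyl-9-BBN reagents with primary alkyl tosylates (CuI, LiOtBu), which has not been used for ring closure. The 22-membered ring closes in the exo-tet mode at a primary carbon, helped by the diaryl ether hinge and the cis C8'=C9' bond, which turn the two chain ends toward each other, and by pseudo-high dilution. No stereocentre is formed; C1' (R) is a spectator because its C–H and C–O bonds are not touched and the boron sits γ to the silyloxy group, so no β-alkoxy elimination is possible. The selectivities needed are vinyl over internal alkene in the hydroboration (steric discrimination by 9-BBN), ring closure over oligomerisation (slow addition) and substitution over elimination at C4' (soft organocopper nucleophile, unhindered primary tosylate). A two-electron displacement was chosen on purpose: no radical or alkylmetal ever sits on C4', which lies five atoms from C8'=C9' and would otherwise close a cyclopentane.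

Step 14
Reactants: 21 protected macrocycle
Product: 22 macrocyclic triphenol with C1'–OTBS [(1'R,8'Z)]
Conditions: ZnBr2 (4 equiv), n-PrSH (8 equiv), CH2Cl2, 0 °C, 15 min, argon
Reagents that add atoms: none
Why: Lewis-acid-assisted thiolysis of the three aryl MOM acetals; the thiol captures the methoxymethyl unit so it cannot alkylate the electron-rich rings, and the brief non-protic conditions should leave the secondary silyl ether, the benzylic C–O bond and the (Z)-alkene intact.

Step 15
Reactants: 22 macrocyclic triphenol with C1'–OTBS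
Product: 23 target, (1'R,8'Z)-macrocyclic diaryl ether with three phenols and the free C1' carbinol (CNP0316989.2)
Conditions: Bu4NF (3 equiv), AcOH (3 equiv), THF, rt
Reagents that add atoms: none
Why: Fluoride-mediated desilylation (Si–O cleavage) buffered with acetic acid frees the (R)-carbinol without acid or strong base that could ionise the benzylic centre.

**Compound list**

1 | 3,4,5-trihydroxybenzaldehyde | O=Cc1cc(O)c(O)c(O)c1 | starting material
2 | 3,5-dihydroxy-4-(prop-2-enyloxy)benzaldehyde | O=Cc1cc(O)c(OCC=C)c(O)c1 | intermediate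
3 | 3,5-bis(methoxymethoxy)-4-(prop-2-enyloxy)benzaldehyde | O=Cc1cc(OCOC)c(OCC=C)c(OCOC)c1 | intermediate
4 | 4-hydroxy-3,5-bis(methoxymethoxy)benzaldehyde | O=Cc1cc(OCOC)c(O)c(OCOC)c1 | intermediate
5 | 3,5-dibromophenol | Oc1cc(Br)cc(Br)c1 | starting material
6 | 1,3-dibromo-5-(methoxymethoxy)benzene | COCOc1cc(Br)cc(Br)c1 | intermediate
7 | [3-bromo-5-(methoxymethoxy)phenyl]lithium | [Li]c1cc(Br)cc(OCOC)c1 | intermediate
8 | [3-bromo-5-(methoxymethoxy)phenyl]boronic acid | COCOc1cc(Br)cc(c1)B(O)O | intermediate
9 | 4-[3-bromo-5-(methoxymethoxy)phenoxy]-3,5-bis(methoxymethoxy)benzaldehyde | O=Cc1cc(OCOC)c(Oc2cc(Br)cc(OCOC)c2)c(OCOC)c1 | intermediate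
10 | (1R)-1-{4-[3-bromo-5-(methoxymethoxy)phenoxy]-3,5-bis(methoxymethoxy)phenyl}prop-2-en-1-ol | COCOc1cc(Br)cc(c1)Oc1c(OCOC)cc(cc1OCOC)[C@H](O)C=C | intermediate
11 | tert-butyl{[(1R)-1-{4-[3-bromo-5-(methoxymethoxy)phenoxy]-3,5-bis(methoxymethoxy)phenyl}prop-2-en-1-yl]oxy}dimethylsilane | COCOc1cc(Br)cc(c1)Oc1c(OCOC)cc(cc1OCOC)[C@H](O[Si](C)(C)C(C)(C)C)C=C | intermediate
12 | hex-5-yn-1-ol | OCCCCC#C | starting material
13 | 5-bromopent-1-ene | BrCCCC=C | starting material
14 | dilithium salt of hex-5-yn-1-ol (lithium alkoxide, lithium acetylide) | [Li]OCCCCC#C[Li] | intermediate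
15 | undec-10-en-5-yn-1-ol | OCCCCC#CCCCC=C | intermediate
16 | (5Z)-undeca-5,10-dien-1-ol | OCCCC/C=C\CCCC=C | intermediate
17 | (5Z)-undeca-5,10-dien-1-yl 4-methylbenzenesulfonate | Cc1ccc(cc1)S(=O)(=O)OCCCC/C=C\CCCC=C | intermediate
18 | (5Z)-11-(9-borabicyclo[3.3.1]nonan-9-yl)undec-5-en-1-yl 4-methylbenzenesulfonate | Cc1ccc(cc1)S(=O)(=O)OCCCC/C=C\CCCCCB1C2CCCC1CCC2 | intermediate
19 | (5Z)-11-{3-[4-((1R)-1-{[tert-butyl(dimethyl)silyl]oxy}prop-2-en-1-yl)-2,6-bis(methoxymethoxy)phenoxy]-5-(methoxymethoxy)phenyl}undec-5-en-1-yl 4-methylbenzenesulfonate | COCOc1cc(CCCCC/C=C\CCCCOS(=O)(=O)c2ccc(C)cc2)cc(c1)Oc1c(OCOC)cc(cc1OCOC)[C@H](O[Si](C)(C)C(C)(C)C)C=C | intermediate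
20 | B-alkyl-9-BBN of 19 (9-BBN boron on C3', (R) at C1', tosylate at C4') | COCOc1cc(CCCCC/C=C\CCCCOS(=O)(=O)c2ccc(C)cc2)cc(c1)Oc1c(OCOC)cc(cc1OCOC)[C@H](O[Si](C)(C)C(C)(C)C)CCB1C2CCCC1CCC2 | intermediate
21 | protected macrocycle, (1'R,8'Z), C1'–OTBS, three phenols as MOM ethers | COCOc1cc2cc(c1)Oc1c(OCOC)cc(cc1OCOC)[C@H](O[Si](C)(C)C(C)(C)C)CCCCCC/C=C\CCCCC2 | intermediate
22 | macrocyclic triphenol, (1'R,8'Z), C1'–OTBS | Oc1cc2cc(c1)Oc1c(O)cc(cc1O)[C@H](O[Si](C)(C)C(C)(C)C)CCCCCC/C=C\CCCCC2 | intermediate
23 | target CNP0316989.2, (1'R,8'Z) | Oc1cc2cc(c1)Oc1c(O)cc(cc1O)[C@H](O)CCCCCC/C=C\CCCCC2 | target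

**Step count and risks**

Total step count: 15. Longest linear sequence: 10 steps (steps 1, 2, 3, 6, 7, 8, 12, 13, 14, 15).

Steps most likely to fail:

1. Step 13 (proposed new method). Oligomerisation may outrun ring closure, and catalyst turnover may be slow or the alkylborane may be lost by protodeboronation at high dilution. Fallback: the two couplings are run in the opposite order, so that C3'–C4' is made by the known intermolecular copper reaction and the ring is closed by the well-precedented intramolecular B-alkyl Suzuki–Miyaura coupling at the ring A–C14' bond. Setting out from 11, 9-BBN (THF) should give the B-alkyl-9-BBN F1. Coupling F1 with tosylate 17 (CuI, LiOtBu, DMF, 60 °C) should give the aryl bromide with the complete C1'–C14' chain and a terminal C13'=C14' alkene F2. 9-BBN then hydroborates only this terminal alkene to give the borane F3, and PdCl2(dppf), AsPh3, Cs2CO3, DMF/THF/H2O under high dilution should close the ring to 21, where the route is rejoined.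

2. Step 6. Transmetalation and C–O bond formation may be too slow at the doubly ortho-substituted, electron-poor phenol, so that protodeboronation and homocoupling of the boronic acid take over. Fallback: the polarity of the ring A partner is reversed to an Ullmann-type coupling of an aryl halide. Setting out from 4 and an excess of dibromide 6 (CuI, picolinic acid, K3PO4, DMSO, 90 °C), monoarylation should give 9 directly, where the route is rejoined; step 5 is then not needed and no new compound arises (F0).

3. Step 7. Facial selectivity may be poor because of uncatalysed background addition or competing coordination of zinc by the MOM ethers. Fallback: enzymatic kinetic resolution. Setting out from 9, vinylmagnesium bromide (THF, −78 °C) should give the racemic allylic alcohol F4. Immobilised Candida antarctica lipase B (Novozym 435) with vinyl acetate in toluene is expected to acylate the (R)-enantiomer only (aryl as the large and vinyl as the medium substituent), giving the (R)-acetate F5, which is separated from the unreacted (S)-alcohol. K2CO3 in MeOH then returns 10, where the route is rejoined.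

**Further compounds**

F1 | step 13 | B-alkyl-9-BBN from 11 (boron on C3', aryl bromide retained) | COCOc1cc(Br)cc(c1)Oc1c(OCOC)cc(cc1OCOC)[C@H](O[Si](C)(C)C(C)(C)C)CCB1C2CCCC1CCC2
F2 | step 13 | aryl bromide with complete C1'–C14' chain, (1'R,8'Z), terminal C13'=C14' alkene | COCOc1cc(Br)cc(c1)Oc1c(OCOC)cc(cc1OCOC)[C@H](O[Si](C)(C)C(C)(C)C)CCCCCC/C=C\CCCC=C
F3 | step 13 | B-alkyl-9-BBN from F2 (boron on C14') | COCOc1cc(Br)cc(c1)Oc1c(OCOC)cc(cc1OCOC)[C@H](O[Si](C)(C)C(C)(C)C)CCCCCC/C=C\CCCCCB1C2CCCC1CCC2
F0 | step 6 | none | none
F4 | step 7 | racemic 1-{4-[3-bromo-5-(methoxymethoxy)phenoxy]-3,5-bis(methoxymethoxy)phenyl}prop-2-en-1-ol | COCOc1cc(Br)cc(c1)Oc1c(OCOC)cc(cc1OCOC)C(O)C=C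
F5 | step 7 | (1R)-1-{4-[3-bromo-5-(methoxymethoxy)phenoxy]-3,5-bis(methoxymethoxy)phenyl}prop-2-en-1-yl acetate | COCOc1cc(Br)cc(c1)Oc1c(OCOC)cc(cc1OCOC)[C@H](OC(C)=O)C=C
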